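A direct plan would take ring A from 2,3,4-trimethoxybenzaldehyde A1 and would move A1 by Dakin oxidation and ortho-formylation to 2-hydroxy-3,4,5-trimethoxybenzaldehyde A2. It would convert 2-methoxy-1-(4-methoxyphenyl)ethan-1-one A3 by enol triflate elimination into the ynol ether 1-methoxy-4-(methoxyethynyl)benzene A4, and would close ring C last by a [Cp*RhCl2]2-catalysed oxidative aldehyde C–H/phenol O–H annulation of A2 with A4. Its weakest steps would be:
- the annulation of A2 with A4, because ynol ethers are untested in it and the aryl and methoxy groups both claim the metal-bearing carbon, so the 2-methoxy-3-aryl isomer could prevail;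
- the elimination of A3 to A4, whose product would hydrate or polymerise on contact with acid and would have to be used at once;
- the oxidation/formylation pair from A1 to A2, two steps that would only move one oxygen and add one carbon on a bought arene.

The route rests on making ring A from a four-membered ring. C6, C7, C8 and C8a of auranetin, all oxygen-bearing, map onto the four carbons of dimethyl squarate; C5–H and C4a come from a vinyl unit that already carries C4 and C3 as a methoxyacetyl group. Heating the resulting 4-alkenyl-4-methoxycyclobutenone opens it to a dienylketene whose 6π closure builds the whole of ring A in one operation, with three methoxy groups in place and the ketene oxygen released as the single hydroxyl at C8a, ortho to the ketone. No ynol ether, no C–H annulation and no Dakin/formylation detour is needed; ring C then closes by Allan–Robinson condensation.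

Key step: step 3

Remark: compounds 5 and 7 are racemic at the quaternary ring carbon; this centre disappears in step 3, and the target is achiral.

Step 1
Reactants: 1 (E)-1,2-bis(tributylstannyl)ethene; 2 dimethyl squarate (3,4-dimethoxycyclobut-3-ene-1,2-dione)
Product: 5 racemic 2,3,4-trimethoxy-4-[(E)-2-(tributylstannyl)ethenyl]cyclobut-2-en-1-one, via vinyllithium 3 (not isolated), via lithium alkoxide 4 (not isolated)
Conditions: n-BuLi (1.0 equiv), THF, −78 °C, 1 h; add to 2, THF, −78 °C; MeOTf (1.5 equiv), −78 to 0 °C; Et3N-deactivated SiO2
Reagents that add atoms: methyl trifluoromethanesulfonate (MeOTf), COS(=O)(=O)C(F)(F)F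
Why: Tin–lithium exchange gives the (E)-vinyllithium with retention, which adds 1,2 to one of the two equivalent carbonyl groups of the squarate (the alkoxide adduct is a deactivated vinylogous ester and should not add again), and O-methylation of the tertiary alkoxide fixes the future C6 methoxy group; the new quaternary centre is racemic and is erased in step 3.

Step 2
Reactants: 5 racemic 2,3,4-trimethoxy-4-[(E)-2-(tributylstannyl)ethenyl]cyclobut-2-en-1-one; 6 methoxyacetyl chloride
Product: 7 racemic 2,3,4-trimethoxy-4-[(1E)-4-methoxy-3-oxobut-1-en-1-yl]cyclobut-2-en-1-one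
Conditions: 6 (1.2 equiv), Pd2(dba)3 (2.5 mol %), P(2-furyl)3 (10 mol %), THF, 40 °C
Reagents that add atoms: none
Why: Stille acylation, in which oxidative addition of the acid chloride to zerovalent palladium, transfer of the alkenyl group from tin with retention of the (E) geometry and reductive elimination should give the enone below the temperature at which the cyclobutenone opens.

Step 3
Reactants: 7 racemic 2,3,4-trimethoxy-4-[(1E)-4-methoxy-3-oxobut-1-en-1-yl]cyclobut-2-en-1-one
Product: 10 1-(2-hydroxy-3,4,5-trimethoxyphenyl)-2-methoxyethan-1-one, via dienylketene 8 (not isolated), via cyclohexadienone 9 (not isolated)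
Conditions: toluene (0.02 M, degassed), 110 °C, 2 h
Reagents that add atoms: none
Why: Thermal conrotatory 4π ring opening of the cyclobutenone cleaves the C1–C4 bond, the C4 methoxy group rotating outward as donors do, so that dienylketene 8 has the alkenyl group cis to the ketene; disrotatory 6π electrocyclisation then joins the ketene carbon to the enone α-carbon (the future C8a–C4a bond) to give cyclohexadienone 9, whose doubly activated C–H should tautomerise at once to phenol 10. The closest known reaction type is the thermal ring expansion of squarate-derived 4-alkenyl- and 4-aryl-4-alkoxycyclobutenones to regiodefined monoprotected hydroquinones. Ring A is the only ring closed, by 6π electrocyclisation at C4a–C8a. No stereocentre is formed, and the racemic centres of 7 and 9 are erased on aromatisation. The selectivity needed is the placing of the four oxygens, and connectivity secures it: the former carbinol carbon keeps its methyl ether and becomes C6 next to C5–H, while the ketene oxygen becomes the only free hydroxyl, at C8a beside the acyl group. Inward rotation of the alkenyl group is needed for closure, and a ketene of the wrong geometry should only revert to 7.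

Step 4
Reactants: 10 1-(2-hydroxy-3,4,5-trimethoxyphenyl)-2-methoxyethan-1-one; 11 4-methoxybenzoic anhydride
Product: 14 auranetin (3,6,7,8-tetramethoxy-2-(4-methoxyphenyl)-4H-chromen-4-one), via aryl ester 12 (not isolated), via 1,3-diketone 13 (not isolated)
Conditions: 11 (4 equiv), sodium 4-methoxybenzoate (2 equiv), neat, 175 °C, 4 h; then KOH, aq. EtOH, reflux, 30 min
Reagents that add atoms: none
Why: Allan–Robinson condensation, in which O-aroylation of the phenol, base-mediated transfer of the aroyl group to the methoxy-bearing α-carbon (Baker–Venkataraman type) and cyclodehydration of the 1,3-diketone should close ring C at O1–C2, the ω-methoxy group ending as the 3-methoxy group; no stereocentre remains.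

Compound list
1 | (E)-1,2-bis(tributylstannyl)ethene | CCCC[Sn](CCCC)(CCCC)/C=C/[Sn](CCCC)(CCCC)CCCC | starting material
2 | dimethyl squarate (3,4-dimethoxycyclobut-3-ene-1,2-dione) | COC1=C(OC)C(=O)C1=O | starting material
3 | vinyllithium ((E)-2-(tributylstannyl)ethenyllithium), formed in the flask | [Li]/C=C/[Sn](CCCC)(CCCC)CCCC | intermediate
4 | lithium alkoxide (lithium salt of racemic 4-hydroxy-2,3-dimethoxy-4-[(E)-2-(tributylstannyl)ethenyl]cyclobut-2-en-1-one), formed in the flask | [Li]OC1(/C=C/[Sn](CCCC)(CCCC)CCCC)C(OC)=C(OC)C1=O | intermediate
5 | racemic 2,3,4-trimethoxy-4-[(E)-2-(tributylstannyl)ethenyl]cyclobut-2-en-1-one | CCCC[Sn](CCCC)(CCCC)/C=C/C1(OC)C(OC)=C(OC)C1=O | intermediate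
6 | methoxyacetyl chloride | COCC(=O)Cl | starting material
7 | racemic 2,3,4-trimethoxy-4-[(1E)-4-methoxy-3-oxobut-1-en-1-yl]cyclobut-2-en-1-one | COCC(=O)/C=C/C1(OC)C(OC)=C(OC)C1=O | intermediate
8 | dienylketene ((3Z,5E)-2,3,4,8-tetramethoxyocta-1,3,5-triene-1,7-dione), formed in the flask | O=C=C(OC)/C(OC)=C(OC)\C=C\C(=O)COC | intermediate
9 | cyclohexadienone (racemic 6-(methoxyacetyl)-2,3,4-trimethoxycyclohexa-2,4-dien-1-one), formed in the flask | COCC(=O)C1C=C(OC)C(OC)=C(OC)C1=O | intermediate
10 | 1-(2-hydroxy-3,4,5-trimethoxyphenyl)-2-methoxyethan-1-one | COCC(=O)c1cc(OC)c(OC)c(OC)c1O | intermediate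
11 | 4-methoxybenzoic anhydride | COc1ccc(cc1)C(=O)OC(=O)c1ccc(OC)cc1 | starting material
12 | aryl ester (2,3,4-trimethoxy-6-(methoxyacetyl)phenyl 4-methoxybenzoate), formed in the flask | COCC(=O)c1cc(OC)c(OC)c(OC)c1OC(=O)c1ccc(OC)cc1 | intermediate
13 | 1,3-diketone (1-(2-hydroxy-3,4,5-trimethoxyphenyl)-2-methoxy-3-(4-methoxyphenyl)propane-1,3-dione, racemic and enolisable), formed in the flask | COC(C(=O)c1ccc(OC)cc1)C(=O)c1cc(OC)c(OC)c(OC)c1O | intermediate
14 | auranetin (3,6,7,8-tetramethoxy-2-(4-methoxyphenyl)-4H-chromen-4-one) | COc1ccc(-c2oc3c(OC)c(OC)c(OC)cc3c(=O)c2OC)cc1 | target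

Total step count: 4. Longest linear sequence: 4 steps (2 → 5 → 7 → 10 → 14).

Steps most likely to fail

Step 3 (key step). The acyl-substituted alkene terminus may close slowly, so that the dienylketene dimerises or is trapped before ring A forms. The fallback sets out from 2 and returns at 10. Vinyllithium would be added to 2 and the alkoxide methylated with MeOTf to give racemic 4-ethenyl-2,3,4-trimethoxycyclobut-2-en-1-one F1. The unbiased vinyl group of F1 should undergo the same ring expansion in refluxing toluene to give 2,3,4-trimethoxyphenol F2. The side chain would then be introduced on F2 after aromatisation, by ortho-acylation with methoxyacetic acid in BF3·OEt2 at 80 °C (acylation and Fries shift to the only free ortho position), which should give 10.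

Step 2. Decarbonylation of the acylpalladium intermediate, protodestannylation by adventitious HCl, or early ring opening may erode the coupling. The fallback sets out from 5 and returns at 7, with the polarity reversed. Iododestannylation of 5 with I2 (CH2Cl2, 0 °C) would give racemic 4-[(E)-2-iodoethenyl]-2,3,4-trimethoxycyclobut-2-en-1-one F3. A carbonylative Stille coupling of F3 with tributyl(methoxymethyl)stannane under CO (1 atm, PdCl2(PPh3)2, THF, 50 °C) would then build the ketone from the vinyl side and should give 7.

Step 4. C-aroylation may stall at the aryl ester, and the hot melt may cause demethylation or decomposition. The fallback sets out from 10 and arrives at 14. Claisen–Schmidt condensation of 10 with 4-methoxybenzaldehyde (KOH, EtOH, rt) would give the α-methoxychalcone (Z)-1-(2-hydroxy-3,4,5-trimethoxyphenyl)-2-methoxy-3-(4-methoxyphenyl)prop-2-en-1-one F4. Oxidative cyclisation of F4 (I2 cat., DMSO, 120 °C) would then close ring C by oxa-Michael addition and dehydrogenation and should give 14.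

Further compounds
F1 | step 3 | racemic 4-ethenyl-2,3,4-trimethoxycyclobut-2-en-1-one | COC1=C(OC)C(OC)(C=C)C1=O
F2 | step 3 | 2,3,4-trimethoxyphenol | COc1ccc(O)c(OC)c1OC
F3 | step 2 | racemic 4-[(E)-2-iodoethenyl]-2,3,4-trimethoxycyclobut-2-en-1-one | COC1=C(OC)C(OC)(/C=C/I)C1=O
F4 | step 4 | (Z)-1-(2-hydroxy-3,4,5-trimethoxyphenyl)-2-methoxy-3-(4-methoxyphenyl)prop-2-en-1-one | COc1ccc(/C=C(\OC)C(=O)c2cc(OC)c(OC)c(OC)c2O)cc1
A1 | direct plan | 2,3,4-trimethoxybenzaldehyde | COc1ccc(C=O)c(OC)c1OC
A2 | direct plan | 2-hydroxy-3,4,5-trimethoxybenzaldehyde | COc1cc(C=O)c(O)c(OC)c1OC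
A3 | direct plan | 2-methoxy-1-(4-methoxyphenyl)ethan-1-one | COCC(=O)c1ccc(OC)cc1
A4 | direct plan | 1-methoxy-4-(methoxyethynyl)benzene | COC#Cc1ccc(OC)cc1
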